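Start at the late end of the runs. After 120 min, an electrophile stirred with protonated nucleophile and free base has come down to 69.9% in beta and 68.3% in eta, although eta holds about twice the free base of beta.

in all of them: electrophile 1.1 M; protonated nucleophile 1.32 M

| run | free base | remark | time |
|---|---|---|---|
| beta | 1.2 M | run made earlier |  |
| epsilon | 1.9 M | run made earlier |  |
| eta | 2.3 M | run made earlier |  |
| red | 1.60 M |  | 2.5 h |
| violet | 2.50 M |  | 2.5 h |

- beta (time / min: electrophile / %, target / %): 25.0: 92.5, 3.0; 50.0: 85.5, 5.8; 80.0: 77.4, 10.3; 120: 69.9, 13.7
- epsilon (time / min: electrophile / %, target / %): 25.0: 92.9, 3.9; 50.0: 85.7, 7.2; 80.0: 77.0, 12.2; 120: 68.4, 16.5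
- eta (time / min: electrophile / %, target / %): 8.00: 97.1, 1.3; 20.0: 93.9, 2.7; 50.0: 84.8, 8.2; 120: 68.3, 16.9

(each reading ± 0.5 percentage points)

- the numbers in the tables scatter with a standard deviation of 0.5 percentage points

- part of the electrophile that has reacted at the end, red
- part of the electrophile that has reacted at the end, violet
- what raising the concentration of free base from its lowest to its highest value here does to the part of the electrophile that has reacted (changes below 5 percentage points count as none) (it falls / no change / it rises)

So you can try folding the readings into one number. Take the logarithm of the fraction left at that late reading in each run, average the three, change sign, and stretch it to the asked time. This gives 0.466, which we call N, the lifetimes elapsed: time counted in the electrophile's own pseudo-first-order lifetime. The part reacted is then one minus e to the power of minus N, which is 37.3%.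

Is one number enough? Read at 50.0 min in epsilon and stretched the same way, it comes to 0.463, so in epsilon the earlier reading and the three-run figure lie on one straight line in the logarithm. Beta and eta, each stretched alone to the asked time, differ in electrophile left by 1.8 points, less than the 5 points that counts. My reckoning therefore gives 37.3% for both red and violet, though violet's free base lies beyond eta's.

The forecast says 37.5% for red, 38% for violet and no change, since the loss “looks zero order in base over this range”.

    electrophile + nucleophile → acid set free + target (k = 0.00110 M⁻¹ s⁻¹)
    nucleophile + acid set free ⇌ protonated nucleophile, settled at all times (K = 7500 M⁻¹)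
    acid set free + free base ⇌ salt of the base (K = 22000 M⁻¹, k = 0.00240 M⁻¹ s⁻¹)
    electrophile + acid set free → side product (k = 0.00380 M⁻¹ s⁻¹)
    nucleophile + acid set free ⇌ idle adduct, settled at all times (K = 0.940 M⁻¹)
    acid set free → by-product carried off (k = 7.90 × 10⁻⁵ s⁻¹)

The flask gives 37.2% for red and 37.2% for violet, a change of 0.083 points, which means no change. Red's result corresponds to N of 0.465. Now read red at 10 h: N stretches to 1.87, which reckons 84.5% reacted. That neighbour gives 82.0%, less than reckoned, with protonated nucleophile down to 60.4% of its charge.

(The runs are calculated with constants of no real substance; noise was put on by code.)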